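**Retrosynthetic overview**
1. Target 25 ⇐ C7-selective acetylation of triol 24 ⇐ anti-elimination of 5,6-epoxy-7-ol 22 (creates C5=C10, keeps the C6–O bond) ⇐ singlet-oxygen ene reaction plus titanium oxygen transfer on the Δ6 alkene of 20.
2. The C13 carbinol of 20 ⇐ Sharpless epoxidation and reductive opening of Z-allylic alcohol 17 ⇐ B-alkyl Suzuki coupling of vinyl compound 12 with vinyl iodide 15.
3. 12 ⇐ bicyclic aldehyde 11 ⇐ catalytic enantioselective intramolecular Diels–Alder reaction of the acyclic trienal 10, which closes both carbocycles and sets C8 and the quaternary C9 in one step.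
4. 10 ⇐ B-alkyl Suzuki coupling of triene 8 (Wittig product of 2,2-dimethylpent-4-enal) with bromo-enal 3 (from methacrolein).
5. Ring order: rings A and B together in step 4; the C5 and C10 stereocentres of the adduct are later erased into the tetrasubstituted alkene.

Convention (one line): locants in the explanations are halimane locants (C4 = CMe2, C5/C10 = ring-fusion carbons, C6/C7 = oxygenated carbons, C8 = CHMe, C9 = quaternary carbon, C11–C16 = side chain with C13 the carbinol); compounds 4 and 5 are taken as purchased.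

Step 1
Reactants: 1 methacrolein
Product: 3 (E)-3-bromo-2-methylprop-2-enal, via dibromide 2 (not isolated)
Conditions: Br2, CH2Cl2, 0 °C; then Et3N, 0 °C → rt
Reagents that add atoms: bromine, BrBr
Why: Bromine adds across the enal alkene and triethylamine then removes HBr from the tertiary α-bromide (bromination–dehydrobromination) to give the more stable E β-bromo enal with Br trans to CHO.

Step 2
Reactants: 4 2,2-dimethylpent-4-enal; 5 (E)-but-2-enyl(triphenyl)phosphonium bromide
Product: 8 (5E,7E)-4,4-dimethylnona-1,5,7-triene, via crotyl ylide 6 (not isolated), via (5Z,7E)-triene 7 (not isolated)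
Conditions: n-BuLi, THF, −78 °C → rt; then I2 (3 mol%), hexane, daylight, rt
Reagents that add atoms: none
Why: Wittig olefination of the non-enolisable α-quaternary aldehyde with the semi-stabilised crotyl ylide builds the diene, and iodine-catalysed isomerisation converts the 5Z isomer into the thermodynamic E,E-diene; no stereocentre is formed.

Step 3
Reactants: 8 (5E,7E)-4,4-dimethylnona-1,5,7-triene; 3 (E)-3-bromo-2-methylprop-2-enal
Product: 10 (2E,8E,10E)-2,7,7-trimethyldodeca-2,8,10-trienal, via alkylborane 9 (not isolated)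
Conditions: 9-BBN, THF, 0 °C → rt; then 3, Pd(dppf)Cl2 (5 mol%), AsPh3, Cs2CO3, DMF–H2O, rt
Reagents that add atoms: none
Why: 9-BBN hydroborates only the monosubstituted terminal alkene, and the primary alkylborane then undergoes B-alkyl Suzuki–Miyaura coupling with the β-bromo enal with retention of the E geometry; no stereocentre is formed.

Step 4
Reactants: 10 (2E,8E,10E)-2,7,7-trimethyldodeca-2,8,10-trienal
Product: 11 (1R,2R,4aS,8aR)-1,2,5,5-tetramethyl-1,2,4a,5,6,7,8,8a-octahydronaphthalene-1-carbaldehyde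
Conditions: (S)-o-tolyl-CBS oxazaborolidine·HNTf2 (20 mol%), CH2Cl2, −78 → −40 °C
Reagents that add atoms: none
Why: Catalytic enantioselective intramolecular Diels–Alder reaction (Corey oxazaborolidinium activation of a 2-methyl enal) in which the catalyst-bound s-trans enal is attacked on the face away from the shielding aryl group (the sense that gives the S exo adduct from methacrolein) through the CHO-endo transition state with the four-atom tether exo, so that both rings close at once as the trans-fused octalin with the C8 methyl cis to the formyl group on the new quaternary C9, the E,E-diene and E-enal geometries fixing the C8/C9 relationship.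

Step 5
Reactants: 11 (1R,2R,4aS,8aR)-1,2,5,5-tetramethyl-1,2,4a,5,6,7,8,8a-octahydronaphthalene-1-carbaldehyde
Product: 12 (1R,2R,4aS,8aR)-1-ethenyl-1,2,5,5-tetramethyl-1,2,4a,5,6,7,8,8a-octahydronaphthalene
Conditions: Ph3PCH3Br, KOtBu, THF, 0 °C → rt
Reagents that add atoms: methyltriphenylphosphonium bromide, C[P+](c1ccccc1)(c1ccccc1)c1ccccc1.[Br-]
Why: Wittig methylenation of the hindered, non-enolisable neopentyl aldehyde cannot epimerise the adjacent quaternary centre and leaves the ring alkene untouched.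

Step 6
Reactants: 13 but-2-yn-1-ol
Product: 15 (Z)-3-iodobut-2-en-1-ol, via alkenylaluminate 14 (not isolated)
Conditions: NaAlH2(OCH2CH2OMe)2, Et2O, 0 °C → rt; then I2, THF, −78 °C; aq. Rochelle salt
Reagents that add atoms: iodine, [I][I]
Why: Hydroxyl-directed trans-hydroalumination of the propargylic alcohol places aluminium on C3 inside a five-membered alkenylaluminate, and iodinolysis with retention gives the Z vinyl iodide (Corey-type hydroalumination–iodination).

Step 7
Reactants: 12 (1R,2R,4aS,8aR)-1-ethenyl-1,2,5,5-tetramethyl-1,2,4a,5,6,7,8,8a-octahydronaphthalene; 15 (Z)-3-iodobut-2-en-1-ol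
Product: 17 (2Z)-3-methyl-5-[(1R,2R,4aS,8aR)-1,2,5,5-tetramethyl-1,2,4a,5,6,7,8,8a-octahydronaphthalen-1-yl]pent-2-en-1-ol, via alkylborane 16 (not isolated)
Conditions: 9-BBN, THF, rt; then 15, Pd(dppf)Cl2 (5 mol%), AsPh3, Cs2CO3, DMF–H2O, rt
Reagents that add atoms: none
Why: 9-BBN selects the monosubstituted vinyl group over the hindered ring alkene, and B-alkyl Suzuki–Miyaura coupling with the Z vinyl iodide proceeds with retention to give the nerol-type Z allylic alcohol; no stereocentre is formed.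

Step 8
Reactants: 17 (2Z)-3-methyl-5-[(1R,2R,4aS,8aR)-1,2,5,5-tetramethyl-1,2,4a,5,6,7,8,8a-octahydronaphthalen-1-yl]pent-2-en-1-ol
Product: 18 [(2S,3R)-3-methyl-3-{2-[(1R,2R,4aS,8aR)-1,2,5,5-tetramethyl-1,2,4a,5,6,7,8,8a-octahydronaphthalen-1-yl]ethyl}oxiran-2-yl]methanol
Conditions: Ti(OiPr)4 (10 mol%), L-(+)-diethyl tartrate (12 mol%), t-BuOOH (2 equiv), 4 Å MS, CH2Cl2, −20 °C
Reagents that add atoms: tert-butyl hydroperoxide, CC(C)(C)OO
Why: Katsuki–Sharpless asymmetric epoxidation with L-(+)-diethyl tartrate converts a Z 3,3-disubstituted allylic alcohol (nerol type) into the (2S,3R)-epoxy alcohol, which fixes C13 as R by reagent control independent of the remote ring stereocentres, while the unfunctionalised ring alkene does not react.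

Step 9
Reactants: 18 [(2S,3R)-3-methyl-3-{2-[(1R,2R,4aS,8aR)-1,2,5,5-tetramethyl-1,2,4a,5,6,7,8,8a-octahydronaphthalen-1-yl]ethyl}oxiran-2-yl]methanol
Product: 20 (3R)-3-methyl-5-[(1R,2R,4aS,8aR)-1,2,5,5-tetramethyl-1,2,4a,5,6,7,8,8a-octahydronaphthalen-1-yl]pent-1-en-3-ol, via epoxy iodide 19 (not isolated)
Conditions: I2, PPh3, imidazole, CH2Cl2, 0 °C; then Zn dust, AcOH, EtOH, rt
Reagents that add atoms: none
Why: Appel-type iodination of the primary alcohol followed by zinc-mediated reductive β-elimination of the epoxy iodide breaks only the C14–O bond, so the C13–O bond and its R configuration are carried into the tertiary allylic alcohol (the epoxygeraniol-to-linalool type of reductive epoxide opening).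

Step 10
Reactants: 20 (3R)-3-methyl-5-[(1R,2R,4aS,8aR)-1,2,5,5-tetramethyl-1,2,4a,5,6,7,8,8a-octahydronaphthalen-1-yl]pent-1-en-3-ol
Product: 22 (3R)-5-[(1R,2S,3R,4R,4aR,8aS)-4,4a-epoxy-3-hydroxy-1,2,5,5-tetramethyldecahydronaphthalen-1-yl]-3-methylpent-1-en-3-ol, via allylic hydroperoxide 21 (not isolated)
Conditions: O2, hν (visible), tetraphenylporphyrin (cat.), Ti(OiPr)4 (10 mol%), CH2Cl2, 0 °C
Reagents that add atoms: oxygen, O=O
Why: Schenck ene reaction of singlet oxygen at the cis-disubstituted ring alkene can only use the axial allylic H5, which lies on the face opposite the C8 methyl, so oxygen is delivered to C7 on that face with shift of the alkene to C5=C6, and the titanium-bound hydroperoxide then passes its distal oxygen to the new trisubstituted alkene syn to the C7–O bond (Adam one-pot hydroxy-epoxidation), setting C7, C6 and C5 on one face.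

Step 11
Reactants: 22 (3R)-5-[(1R,2S,3R,4R,4aR,8aS)-4,4a-epoxy-3-hydroxy-1,2,5,5-tetramethyldecahydronaphthalen-1-yl]-3-methylpent-1-en-3-ol
Product: 24 (1S,2R,3S,4R)-4-[(3R)-3-hydroxy-3-methylpent-4-en-1-yl]-3,4,8,8-tetramethyl-1,2,3,4,5,6,7,8-octahydronaphthalene-1,2-diol, via tris-silyl ether 23 (not isolated)
Conditions: TMSOTf (3.5 equiv), 2,6-lutidine (5 equiv), CH2Cl2, −78 → −40 °C; then K2CO3 (cat.), MeOH, rt
Reagents that add atoms: none
Why: Noyori-type silyl triflate–amine isomerisation of a trisubstituted epoxide to an allylic silyl ether, in which the silylated epoxide ionises at the tertiary C5 and the anti-periplanar axial H10 is removed by the base to give the tetrasubstituted C5=C10 alkene while the C6–O bond and hence the cis-6,7-diol configuration are retained, after which methanolysis frees the three hydroxyl groups.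

Step 12
Reactants: 24 (1S,2R,3S,4R)-4-[(3R)-3-hydroxy-3-methylpent-4-en-1-yl]-3,4,8,8-tetramethyl-1,2,3,4,5,6,7,8-octahydronaphthalene-1,2-diol
Product: 25 (1S,2R,3S,4R)-1-hydroxy-4-[(3R)-3-hydroxy-3-methylpent-4-en-1-yl]-3,4,8,8-tetramethyl-1,2,3,4,5,6,7,8-octahydronaphthalen-2-yl acetate
Conditions: Ac2O (1.1 equiv), pyridine, CH2Cl2, −20 → 0 °C
Reagents that add atoms: acetic anhydride, CC(=O)OC(C)=O
Why: Kinetic O-acetylation distinguishes the equatorial, less hindered C7 hydroxyl from the pseudoaxial allylic C6 hydroxyl next to the gem-dimethyl-flanked alkene carbon and from the tertiary C13 hydroxyl, giving the 7-monoacetate.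

**Compound list**
1 | methacrolein (2-methylprop-2-enal) | C=C(C)C=O | starting material
2 | 2,3-dibromo-2-methylpropanal | O=CC(C)(Br)CBr | intermediate
3 | (E)-3-bromo-2-methylprop-2-enal | O=C/C(C)=C/Br | intermediate
4 | 2,2-dimethylpent-4-enal | C=CCC(C)(C)C=O | starting material
5 | (E)-but-2-enyl(triphenyl)phosphonium bromide | C/C=C/C[P+](c1ccccc1)(c1ccccc1)c1ccccc1.[Br-] | starting material
6 | (E)-but-2-enylidene(triphenyl)phosphorane (crotyl ylide) | C/C=C/C=P(c1ccccc1)(c1ccccc1)c1ccccc1 | intermediate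
7 | (5Z,7E)-4,4-dimethylnona-1,5,7-triene | C=CCC(C)(C)/C=C\C=C\C | intermediate
8 | (5E,7E)-4,4-dimethylnona-1,5,7-triene | C=CCC(C)(C)/C=C/C=C/C | intermediate
9 | 9-[(5E,7E)-4,4-dimethylnona-5,7-dien-1-yl]-9-borabicyclo[3.3.1]nonane | C/C=C/C=C/C(C)(C)CCCB1C2CCCC1CCC2 | intermediate
10 | (2E,8E,10E)-2,7,7-trimethyldodeca-2,8,10-trienal | O=C/C(C)=C/CCCC(C)(C)/C=C/C=C/C | intermediate
11 | (1R,2R,4aS,8aR)-1,2,5,5-tetramethyl-1,2,4a,5,6,7,8,8a-octahydronaphthalene-1-carbaldehyde (trans-fused; CHO, C2 methyl and H-8a on one face) | O=C[C@@]1(C)[C@@H]2CCCC(C)(C)[C@H]2C=C[C@H]1C | intermediate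
12 | (1R,2R,4aS,8aR)-1-ethenyl-1,2,5,5-tetramethyl-1,2,4a,5,6,7,8,8a-octahydronaphthalene | C=C[C@@]1(C)[C@@H]2CCCC(C)(C)[C@H]2C=C[C@H]1C | intermediate
13 | but-2-yn-1-ol | CC#CCO | starting material
14 | sodium 2,2-bis(2-methoxyethoxy)-3-methyl-2,5-dihydro-1,2-oxaaluminol-2-uide (cyclic alkenylaluminate) | CC1=CCO[Al-]1(OCCOC)OCCOC.[Na+] | intermediate
15 | (Z)-3-iodobut-2-en-1-ol | C/C(I)=C/CO | intermediate
16 | 9-{2-[(1R,2R,4aS,8aR)-1,2,5,5-tetramethyl-1,2,4a,5,6,7,8,8a-octahydronaphthalen-1-yl]ethyl}-9-borabicyclo[3.3.1]nonane | B1(CC[C@@]2(C)[C@@H]3CCCC(C)(C)[C@H]3C=C[C@H]2C)C4CCCC1CCC4 | intermediate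
17 | (2Z)-3-methyl-5-[(1R,2R,4aS,8aR)-1,2,5,5-tetramethyl-1,2,4a,5,6,7,8,8a-octahydronaphthalen-1-yl]pent-2-en-1-ol | OC/C=C(/C)CC[C@@]1(C)[C@@H]2CCCC(C)(C)[C@H]2C=C[C@H]1C | intermediate
18 | [(2S,3R)-3-methyl-3-{2-[(1R,2R,4aS,8aR)-1,2,5,5-tetramethyl-1,2,4a,5,6,7,8,8a-octahydronaphthalen-1-yl]ethyl}oxiran-2-yl]methanol | OC[C@@H]1O[C@]1(C)CC[C@@]2(C)[C@@H]3CCCC(C)(C)[C@H]3C=C[C@H]2C | intermediate
19 | (2R,3R)-2-(iodomethyl)-3-methyl-3-{2-[(1R,2R,4aS,8aR)-1,2,5,5-tetramethyl-1,2,4a,5,6,7,8,8a-octahydronaphthalen-1-yl]ethyl}oxirane | IC[C@@H]1O[C@]1(C)CC[C@@]2(C)[C@@H]3CCCC(C)(C)[C@H]3C=C[C@H]2C | intermediate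
20 | (3R)-3-methyl-5-[(1R,2R,4aS,8aR)-1,2,5,5-tetramethyl-1,2,4a,5,6,7,8,8a-octahydronaphthalen-1-yl]pent-1-en-3-ol | C=C[C@](C)(O)CC[C@@]1(C)[C@@H]2CCCC(C)(C)[C@H]2C=C[C@H]1C | intermediate
21 | (3R)-5-[(1S,2S,3S,8aS)-3-hydroperoxy-1,2,5,5-tetramethyl-1,2,3,5,6,7,8,8a-octahydronaphthalen-1-yl]-3-methylpent-1-en-3-ol (OOH trans to the adjacent ring methyl) | C=C[C@](C)(O)CC[C@@]1(C)[C@@H]2CCCC(C)(C)C2=C[C@H](OO)[C@H]1C | intermediate
22 | (3R)-5-[(1R,2S,3R,4R,4aR,8aS)-4,4a-epoxy-3-hydroxy-1,2,5,5-tetramethyldecahydronaphthalen-1-yl]-3-methylpent-1-en-3-ol (epoxide and ring OH on the same face) | C=C[C@](C)(O)CC[C@@]1(C)[C@@H]2CCCC(C)(C)[C@]23O[C@@H]3[C@H](O)[C@H]1C | intermediate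
23 | tris(trimethylsilyl) ether of 24 | C=C[C@](C)(O[Si](C)(C)C)CC[C@@]1(C)C2=C([C@H](O[Si](C)(C)C)[C@H](O[Si](C)(C)C)[C@H]1C)C(C)(C)CCC2 | intermediate
24 | (1S,2R,3S,4R)-4-[(3R)-3-hydroxy-3-methylpent-4-en-1-yl]-3,4,8,8-tetramethyl-1,2,3,4,5,6,7,8-octahydronaphthalene-1,2-diol | C=C[C@](C)(O)CC[C@@]1(C)C2=C([C@H](O)[C@H](O)[C@H]1C)C(C)(C)CCC2 | intermediate
25 | CNP0126002.3, (1S,2R,3S,4R)-1-hydroxy-4-[(3R)-3-hydroxy-3-methylpent-4-en-1-yl]-3,4,8,8-tetramethyl-1,2,3,4,5,6,7,8-octahydronaphthalen-2-yl acetate | C=C[C@](C)(O)CC[C@@]1(C)C2=C([C@H](O)[C@H](OC(C)=O)[C@H]1C)C(C)(C)CCC2 | target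

**Step count**
Total: 12 steps (steps 1 and 6 prepare the two coupling partners). Longest linear sequence: 10 steps (2 → 3 → 4 → 5 → 7 → 8 → 9 → 10 → 11 → 12, from 2,2-dimethylpent-4-enal).

**Three steps most likely to fail**

Step 4 (Diels–Alder bicyclisation). The risks are a slow reaction of the trisubstituted enal, incomplete endo selectivity, and the sense or level of enantio-induction; the sense assigned to the (S)-catalyst rests on the reported methacrolein result and has not been checked for this substrate. If only the sense is wrong, the mirror-image catalyst is used. The fallback changes the source of facial control to a covalently bound auxiliary and the cycloaddition to an ionic (Gassman-type) Diels–Alder reaction. It sets out from 10, which is acetalised with the appropriate anti-pentane-2,4-diol enantiomer (PPTS, benzene, Dean–Stark) to 2-[(2E,8E,10E)-7,7-dimethyldodeca-2,8,10-trien-2-yl]-trans-4,6-dimethyl-1,3-dioxane F1. TMSOTf in CH2Cl2 at −78 °C ionises F1 to the alkoxy-allyl cation, which cyclises under control of the C2-symmetric acetal to trans-4,6-dimethyl-2-[(1R,2R,4aS,8aR)-1,2,5,5-tetramethyl-1,2,4a,5,6,7,8,8a-octahydronaphthalen-1-yl]-1,3-dioxane F2. Aqueous HCl in THF hydrolyses F2 and the route is rejoined at 11. The diol enantiomer that leads to 11 is chosen by trial.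

Step 10 (photo-oxygenation). The cis-disubstituted alkene is hindered on both faces (adjacent C8 methyl on one, 1,3-related C9 methyl on the other) and may react slowly or be over-oxidised. The fallback installs the first oxygen by epoxidation and base-induced isomerisation instead of an ene reaction. It sets out from 20, which with mCPBA (NaHCO3, CH2Cl2, 0 °C) gives (3R)-5-[(1S,2S,3R,4S,4aS,8aR)-3,4-epoxy-1,2,5,5-tetramethyldecahydronaphthalen-1-yl]-3-methylpent-1-en-3-ol F3 (epoxide anti to the C8 methyl). Et2Al–TMP (benzene, 0 °C) removes the syn axial H5 to give the allylic alcohol (3R)-5-[(1S,2S,3S,8aS)-3-hydroxy-1,2,5,5-tetramethyl-1,2,3,5,6,7,8,8a-octahydronaphthalen-1-yl]-3-methylpent-1-en-3-ol F4. Hydroxyl-directed epoxidation with VO(acac)2 and t-BuOOH (1.0 equiv, CH2Cl2, 0 °C) then rejoins the route at 22.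

Step 11 (epoxide to allylic alcohol). Ionisation at C5 next to the gem-dimethyl carbon could lead to a 1,2-methyl shift or to hydride shift giving the 6-ketone. The fallback opens the epoxide by single-electron transfer instead of ionisation. It sets out from 22, which is treated with Cp2TiCl (trivalent titanium, made from Cp2TiCl2 and Mn dust), 2,4,6-collidine and TMSCl in THF at rt. Homolysis of the C5–O bond gives the tertiary C5 radical, which is trapped by a second Cp2TiCl and loses H10 by β-hydride elimination; cationic skeletal shifts are not possible on this path. After the same methanolysis the route is rejoined at 24, and no new isolable compound is passed.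

Further compounds
F1 | step 4 | 2-[(2E,8E,10E)-7,7-dimethyldodeca-2,8,10-trien-2-yl]-trans-4,6-dimethyl-1,3-dioxane (one enantiomer; diol stereochemistry not shown here or in F2) | C/C=C/C=C/C(C)(C)CCC/C=C(\C)C1OC(C)CC(C)O1
F2 | step 4 | trans-4,6-dimethyl-2-[(1R,2R,4aS,8aR)-1,2,5,5-tetramethyl-1,2,4a,5,6,7,8,8a-octahydronaphthalen-1-yl]-1,3-dioxane | C1(OC(C)CC(C)O1)[C@@]2(C)[C@@H]3CCCC(C)(C)[C@H]3C=C[C@H]2C
F3 | step 10 | (3R)-5-[(1S,2S,3R,4S,4aS,8aR)-3,4-epoxy-1,2,5,5-tetramethyldecahydronaphthalen-1-yl]-3-methylpent-1-en-3-ol | C=C[C@](C)(O)CC[C@@]1(C)[C@@H]2CCCC(C)(C)[C@H]2[C@@H]3O[C@@H]3[C@H]1C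
F4 | step 10 | (3R)-5-[(1S,2S,3S,8aS)-3-hydroxy-1,2,5,5-tetramethyl-1,2,3,5,6,7,8,8a-octahydronaphthalen-1-yl]-3-methylpent-1-en-3-ol | C=C[C@](C)(O)CC[C@@]1(C)[C@@H]2CCCC(C)(C)C2=C[C@H](O)[C@H]1C
F0 | step 11 | none | none
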